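**Assumption:** the target SMILES has no stereocentre (the molecule is achiral), so there is no enantiomer to control. Chiral intermediates are made as racemates or mixtures, and their stereocentres disappear on aromatisation or deoxygenation.

## Retrosynthetic overview

1. Target 25 ⇐ hydrogenolysis of pentabenzyl ether 24 ⇐ ionic deoxygenation of carbinol 23 ⇐ aryllithium from bromide 21 (para-bromination and O-benzylation of phenol 19) plus aldehyde 12.
2. Phenol 19 ⇐ isoaromatisation of arylidene vinylogous ester 18 ⇐ key intermolecular aldol of the lithium enolate of 15 with aldehyde 12 (brings in a 4-oxybenzyl unit and fixes OMe versus OH).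
3. 15 ⇐ O-methylation of 2-benzyl dione 14 ⇐ Knoevenagel condensation with in-situ reduction of dione 11 and aldehyde 12.
4. 11 ⇐ Michael addition, Claisen cyclisation and decarboxylation of diethyl malonate 7 on enone 6 ⇐ Wittig reaction of aldehyde 4 ⇐ acid 1.
5. Ring order: only the central ring is built (as a cyclohexane-1,3-dione in step 5, aromatised in step 10); the four outer benzene rings are bought.

## Route

Step 1
Reactants: 1 3-(3-hydroxyphenyl)propanoic acid
Product: 2 benzyl 3-[3-(benzyloxy)phenyl]propanoate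
Conditions: BnBr (2.3 equiv), K2CO3, DMF, 60 °C
Reagents that add atoms: benzyl bromide, BrCc1ccccc1
Why: Double O-alkylation (Williamson ether synthesis and carboxylate esterification) protects the phenol as a benzyl ether that lasts to the final step.

Step 2
Reactants: 2 benzyl 3-[3-(benzyloxy)phenyl]propanoate
Product: 3 3-[3-(benzyloxy)phenyl]propan-1-ol
Conditions: LiAlH4, THF, 0 °C to rt; H2O work-up
Reagents that add atoms: none
Why: Hydride reduction of the ester gives the primary alcohol while the aryl benzyl ether is inert.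

Step 3
Reactants: 3 3-[3-(benzyloxy)phenyl]propan-1-ol
Product: 4 3-[3-(benzyloxy)phenyl]propanal
Conditions: Dess–Martin periodinane, CH2Cl2, rt
Reagents that add atoms: none
Why: Dess–Martin oxidation stops cleanly at the aldehyde under neutral conditions.

Step 4
Reactants: 4 3-[3-(benzyloxy)phenyl]propanal; 5 1-(triphenyl-λ5-phosphanylidene)propan-2-one
Product: 6 (3E)-6-[3-(benzyloxy)phenyl]hex-3-en-2-one
Conditions: toluene, 80 °C
Reagents that add atoms: none
Why: Wittig olefination with a stabilised ylide gives the E-enone without the self-condensation that an aldol with acetone would risk.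

Step 5
Reactants: 6 (3E)-6-[3-(benzyloxy)phenyl]hex-3-en-2-one; 7 diethyl malonate
Product: 11 5-{2-[3-(benzyloxy)phenyl]ethyl}cyclohexane-1,3-dione, via Michael adduct 8 (not isolated), via cyclic keto ester 9 (not isolated), via keto acid 10 (not isolated)
Conditions: NaOEt, EtOH, reflux; then aq. NaOH, reflux; then aq. HCl, 80 °C
Reagents that add atoms: none
Why: Intermolecular Michael addition of the malonate anion, intramolecular Claisen (Dieckmann-type) cyclisation, saponification and decarboxylation build the central ring as in the classical dimedone synthesis.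

Step 6
Reactants: 11 5-{2-[3-(benzyloxy)phenyl]ethyl}cyclohexane-1,3-dione; 12 4-(benzyloxy)benzaldehyde
Product: 14 2-[4-(benzyloxy)benzyl]-5-{2-[3-(benzyloxy)phenyl]ethyl}cyclohexane-1,3-dione, via alkylidene dione 13 (not isolated)
Conditions: Hantzsch ester (diethyl 2,6-dimethyl-1,4-dihydropyridine-3,5-dicarboxylate, 1.05 equiv), L-proline (20 mol%), CH2Cl2, rt
Reagents that add atoms: none
Why: Proline-catalysed Knoevenagel condensation gives the alkylidene dione, which hydride transfer from the Hantzsch ester reduces before a second dione can add (reductive C-benzylation).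

Step 7
Reactants: 14 2-[4-(benzyloxy)benzyl]-5-{2-[3-(benzyloxy)phenyl]ethyl}cyclohexane-1,3-dione
Product: 15 2-[4-(benzyloxy)benzyl]-5-{2-[3-(benzyloxy)phenyl]ethyl}-3-methoxycyclohex-2-en-1-one (racemic)
Conditions: MeOH, TsOH·H2O (cat.), 3 Å MS, reflux
Reagents that add atoms: methanol, CO
Why: Acid-catalysed enol etherification of the symmetric dione can give only one vinylogous ester, which marks one oxygen as the future OMe.

Step 8
Reactants: 15 2-[4-(benzyloxy)benzyl]-5-{2-[3-(benzyloxy)phenyl]ethyl}-3-methoxycyclohex-2-en-1-one; 12 4-(benzyloxy)benzaldehyde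
Product: 16 6-{[4-(benzyloxy)phenyl](hydroxy)methyl}-2-[4-(benzyloxy)benzyl]-5-{2-[3-(benzyloxy)phenyl]ethyl}-3-methoxycyclohex-2-en-1-one (racemic mixture of diastereomers)
Conditions: LiN(i-Pr)2 (1.1 equiv), THF, −78 °C; then 12, −78 °C; AcOH quench at −78 °C
Reagents that add atoms: none
Why: Kinetic deprotonation at the alpha-prime carbon of the vinylogous ester (Stork–Danheiser enolate) and intermolecular aldol addition to the non-enolisable aldehyde form the new C–C bond; the new stereocentres are not controlled because steps 9 and 10 erase them.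

Step 9
Reactants: 16 aldol adduct (name as in step 8)
Product: 18 (6E)-2-[4-(benzyloxy)benzyl]-6-[4-(benzyloxy)benzylidene]-5-{2-[3-(benzyloxy)phenyl]ethyl}-3-methoxycyclohex-2-en-1-one (racemic), via mesylate 17 (not isolated)
Conditions: MsCl, Et3N, CH2Cl2, 0 °C; then DBU, rt
Reagents that add atoms: none
Why: Mesylation followed by E1cB elimination gives the conjugated arylidene ketone; its geometry does not matter for the next step.

Step 10
Reactants: 18 arylidene enone (name as in step 9)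
Product: 19 2,6-bis[4-(benzyloxy)benzyl]-3-{2-[3-(benzyloxy)phenyl]ethyl}-5-methoxyphenol
Conditions: RhCl3·3H2O (10 mol%), MeOH, 80 °C (sealed tube)
Reagents that add atoms: none
Why: Rhodium hydride-mediated migration of the exocyclic C=C into the ring gives a cyclohexadienone that tautomerises irreversibly to the phenol (isoaromatisation); methanol is used so that no alkoxy exchange can occur.

Step 11
Reactants: 19 2,6-bis[4-(benzyloxy)benzyl]-3-{2-[3-(benzyloxy)phenyl]ethyl}-5-methoxyphenol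
Product: 20 2,6-bis[4-(benzyloxy)benzyl]-4-bromo-3-{2-[3-(benzyloxy)phenyl]ethyl}-5-methoxyphenol
Conditions: NBS (1.0 equiv), MeCN, −20 to 0 °C, dark
Reagents that add atoms: N-bromosuccinimide, O=C1CCC(=O)N1Br
Why: Electrophilic aromatic bromination goes to the only free position of the central ring (para to OH, ortho to OMe), which is far more nucleophilic than the mono-alkoxy rings.

Step 12
Reactants: 20 2,6-bis[4-(benzyloxy)benzyl]-4-bromo-3-{2-[3-(benzyloxy)phenyl]ethyl}-5-methoxyphenol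
Product: 21 1-(benzyloxy)-2,6-bis[4-(benzyloxy)benzyl]-4-bromo-3-{2-[3-(benzyloxy)phenyl]ethyl}-5-methoxybenzene
Conditions: BnBr, K2CO3, DMF, 60 °C
Reagents that add atoms: benzyl bromide, BrCc1ccccc1
Why: Williamson etherification masks the acidic phenol before the organolithium step with a group that the final hydrogenolysis removes.

Step 13
Reactants: 21 1-(benzyloxy)-2,6-bis[4-(benzyloxy)benzyl]-4-bromo-3-{2-[3-(benzyloxy)phenyl]ethyl}-5-methoxybenzene; 12 4-(benzyloxy)benzaldehyde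
Product: 23 [4-(benzyloxy)phenyl](4-(benzyloxy)-3,5-bis[4-(benzyloxy)benzyl]-2-{2-[3-(benzyloxy)phenyl]ethyl}-6-methoxyphenyl)methanol (racemic), via aryllithium 22 (not isolated)
Conditions: n-BuLi (1.1 equiv), THF, −78 °C; then 12, −78 to 0 °C; H2O
Reagents that add atoms: none
Why: Bromine–lithium exchange is faster than any deprotonation at −78 °C, and the aryllithium (stabilised by the ortho OMe) adds 1,2 to the aldehyde; the racemic carbinol centre is removed in step 14.

Step 14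
Reactants: 23 diaryl carbinol (name as in step 13)
Product: 24 1-(benzyloxy)-2,4,6-tris[4-(benzyloxy)benzyl]-3-{2-[3-(benzyloxy)phenyl]ethyl}-5-methoxybenzene
Conditions: Et3SiH (3 equiv), CF3CO2H, CH2Cl2, 0 °C
Reagents that add atoms: none
Why: Ionic hydrogenation works because the doubly benzylic, electron-rich carbinol ionises readily and the cation is trapped by silane hydride.

Step 15
Reactants: 24 1-(benzyloxy)-2,4,6-tris[4-(benzyloxy)benzyl]-3-{2-[3-(benzyloxy)phenyl]ethyl}-5-methoxybenzene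
Product: 25 2,4,6-tris(4-hydroxybenzyl)-3-[2-(3-hydroxyphenyl)ethyl]-5-methoxyphenol
Conditions: H2 (1 atm), 10% Pd/C, EtOAc/MeOH, rt
Reagents that add atoms: none
Why: Catalytic hydrogenolysis cleaves all five O-benzyl ethers while the diarylmethane C–C bonds and the methyl ether are untouched.

## Compound list

1 | 3-(3-hydroxyphenyl)propanoic acid | OC(=O)CCc1cccc(O)c1 | starting material
2 | benzyl 3-[3-(benzyloxy)phenyl]propanoate | O=C(CCc1cccc(OCc2ccccc2)c1)OCc1ccccc1 | intermediate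
3 | 3-[3-(benzyloxy)phenyl]propan-1-ol | OCCCc1cccc(OCc2ccccc2)c1 | intermediate
4 | 3-[3-(benzyloxy)phenyl]propanal | O=CCCc1cccc(OCc2ccccc2)c1 | intermediate
5 | 1-(triphenyl-λ5-phosphanylidene)propan-2-one | CC(=O)C=P(c1ccccc1)(c1ccccc1)c1ccccc1 | starting material
6 | (3E)-6-[3-(benzyloxy)phenyl]hex-3-en-2-one | CC(=O)/C=C/CCc1cccc(OCc2ccccc2)c1 | intermediate
7 | diethyl malonate | CCOC(=O)CC(=O)OCC | starting material
8 | Michael adduct: diethyl 2-{1-[3-(benzyloxy)phenyl]-5-oxohexan-3-yl}propanedioate (racemic; not isolated) | CCOC(=O)C(C(=O)OCC)C(CCc1cccc(OCc2ccccc2)c1)CC(C)=O | intermediate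
9 | cyclic keto ester: ethyl 6-{2-[3-(benzyloxy)phenyl]ethyl}-2,4-dioxocyclohexane-1-carboxylate (racemic; present as its sodium enolate; not isolated) | CCOC(=O)C1C(CCc2cccc(OCc3ccccc3)c2)CC(=O)CC1=O | intermediate
10 | keto acid: 6-{2-[3-(benzyloxy)phenyl]ethyl}-2,4-dioxocyclohexane-1-carboxylic acid (racemic; not isolated) | OC(=O)C1C(CCc2cccc(OCc3ccccc3)c2)CC(=O)CC1=O | intermediate
11 | 5-{2-[3-(benzyloxy)phenyl]ethyl}cyclohexane-1,3-dione | O=C1CC(CCc2cccc(OCc3ccccc3)c2)CC(=O)C1 | intermediate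
12 | 4-(benzyloxy)benzaldehyde | O=Cc1ccc(OCc2ccccc2)cc1 | starting material
13 | alkylidene dione: 2-[4-(benzyloxy)benzylidene]-5-{2-[3-(benzyloxy)phenyl]ethyl}cyclohexane-1,3-dione (not isolated) | O=C1CC(CCc2cccc(OCc3ccccc3)c2)CC(=O)C1=Cc1ccc(OCc2ccccc2)cc1 | intermediate
14 | 2-[4-(benzyloxy)benzyl]-5-{2-[3-(benzyloxy)phenyl]ethyl}cyclohexane-1,3-dione (mainly enol form) | O=C1CC(CCc2cccc(OCc3ccccc3)c2)CC(=O)C1Cc1ccc(OCc2ccccc2)cc1 | intermediate
15 | 2-[4-(benzyloxy)benzyl]-5-{2-[3-(benzyloxy)phenyl]ethyl}-3-methoxycyclohex-2-en-1-one (racemic) | COC1=C(Cc2ccc(OCc3ccccc3)cc2)C(=O)CC(CCc2cccc(OCc3ccccc3)c2)C1 | intermediate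
16 | 6-{[4-(benzyloxy)phenyl](hydroxy)methyl}-2-[4-(benzyloxy)benzyl]-5-{2-[3-(benzyloxy)phenyl]ethyl}-3-methoxycyclohex-2-en-1-one (racemic; 5,6-trans; both carbinol epimers) | COC1=C(Cc2ccc(OCc3ccccc3)cc2)C(=O)C(C(O)c2ccc(OCc3ccccc3)cc2)C(CCc2cccc(OCc3ccccc3)c2)C1 | intermediate
17 | mesylate: methanesulfonate ester of 16 (not isolated) | COC1=C(Cc2ccc(OCc3ccccc3)cc2)C(=O)C(C(OS(C)(=O)=O)c2ccc(OCc3ccccc3)cc2)C(CCc2cccc(OCc3ccccc3)c2)C1 | intermediate
18 | (6E)-2-[4-(benzyloxy)benzyl]-6-[4-(benzyloxy)benzylidene]-5-{2-[3-(benzyloxy)phenyl]ethyl}-3-methoxycyclohex-2-en-1-one (racemic) | COC1=C(Cc2ccc(OCc3ccccc3)cc2)C(=O)/C(=C/c2ccc(OCc3ccccc3)cc2)C(CCc2cccc(OCc3ccccc3)c2)C1 | intermediate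
19 | 2,6-bis[4-(benzyloxy)benzyl]-3-{2-[3-(benzyloxy)phenyl]ethyl}-5-methoxyphenol | COc1cc(CCc2cccc(OCc3ccccc3)c2)c(Cc2ccc(OCc3ccccc3)cc2)c(O)c1Cc1ccc(OCc2ccccc2)cc1 | intermediate
20 | 2,6-bis[4-(benzyloxy)benzyl]-4-bromo-3-{2-[3-(benzyloxy)phenyl]ethyl}-5-methoxyphenol | COc1c(Br)c(CCc2cccc(OCc3ccccc3)c2)c(Cc2ccc(OCc3ccccc3)cc2)c(O)c1Cc1ccc(OCc2ccccc2)cc1 | intermediate
21 | 1-(benzyloxy)-2,6-bis[4-(benzyloxy)benzyl]-4-bromo-3-{2-[3-(benzyloxy)phenyl]ethyl}-5-methoxybenzene | COc1c(Br)c(CCc2cccc(OCc3ccccc3)c2)c(Cc2ccc(OCc3ccccc3)cc2)c(OCc2ccccc2)c1Cc1ccc(OCc2ccccc2)cc1 | intermediate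
22 | aryllithium: (4-(benzyloxy)-3,5-bis[4-(benzyloxy)benzyl]-2-{2-[3-(benzyloxy)phenyl]ethyl}-6-methoxyphenyl)lithium (not isolated) | COc1c([Li])c(CCc2cccc(OCc3ccccc3)c2)c(Cc2ccc(OCc3ccccc3)cc2)c(OCc2ccccc2)c1Cc1ccc(OCc2ccccc2)cc1 | intermediate
23 | [4-(benzyloxy)phenyl](4-(benzyloxy)-3,5-bis[4-(benzyloxy)benzyl]-2-{2-[3-(benzyloxy)phenyl]ethyl}-6-methoxyphenyl)methanol (racemic) | COc1c(C(O)c2ccc(OCc3ccccc3)cc2)c(CCc2cccc(OCc3ccccc3)c2)c(Cc2ccc(OCc3ccccc3)cc2)c(OCc2ccccc2)c1Cc1ccc(OCc2ccccc2)cc1 | intermediate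
24 | 1-(benzyloxy)-2,4,6-tris[4-(benzyloxy)benzyl]-3-{2-[3-(benzyloxy)phenyl]ethyl}-5-methoxybenzene | COc1c(Cc2ccc(OCc3ccccc3)cc2)c(CCc2cccc(OCc3ccccc3)c2)c(Cc2ccc(OCc3ccccc3)cc2)c(OCc2ccccc2)c1Cc1ccc(OCc2ccccc2)cc1 | intermediate
25 | 2,4,6-tris(4-hydroxybenzyl)-3-[2-(3-hydroxyphenyl)ethyl]-5-methoxyphenol (achiral) | COc1c(Cc2ccc(O)cc2)c(O)c(Cc2ccc(O)cc2)c(CCc2cccc(O)c2)c1Cc1ccc(O)cc1 | target

## Step count and risks

Total steps: 15. Longest linear sequence: 15 steps (1 → 25); compounds 5, 7 and 12 are bought.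

Steps most likely to fail:

**Step 8 (aldol at the hindered alpha-prime carbon).** The lithium aldolate may form slowly next to the substituted C5 or revert by retro-aldol. The fallback sets out from 15 and comes back at 16. Compound 15 is deprotonated with LiN(i-Pr)2 and silylated with Me3SiCl to give the isolable silyl dienol ether ({6-[4-(benzyloxy)benzyl]-3-{2-[3-(benzyloxy)phenyl]ethyl}-5-methoxycyclohexa-1,5-dien-1-yl}oxy)trimethylsilane F1. A Mukaiyama aldol addition of F1 to aldehyde 12, promoted by BF3·OEt2 in CH2Cl2 at −78 °C, then gives 16 after aqueous work-up. This addition is irreversible under the Lewis-acid conditions, and any dehydration to 18 is harmless.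

**Step 10 (isoaromatisation).** The exocyclic alkene may not migrate cleanly into the crowded ring. The fallback sets out from 15 and comes back at 19; it aromatises first and forms the C–C bond afterwards. The lithium enolate of 15 is selenenylated with PhSeBr to give 2-[4-(benzyloxy)benzyl]-5-{2-[3-(benzyloxy)phenyl]ethyl}-3-methoxy-6-(phenylselanyl)cyclohex-2-en-1-one F2. Oxidation with H2O2 and pyridine causes selenoxide syn-elimination, and the dienone tautomerises to 2-[4-(benzyloxy)benzyl]-5-{2-[3-(benzyloxy)phenyl]ethyl}-3-methoxyphenol F3. The bromomagnesium phenoxide of F3 (EtMgBr, toluene) adds ortho-specifically to aldehyde 12, an aldol-type hydroxyalkylation through a chelated transition state at the position that is also para to OMe. This gives 2-{[4-(benzyloxy)phenyl](hydroxy)methyl}-6-[4-(benzyloxy)benzyl]-3-{2-[3-(benzyloxy)phenyl]ethyl}-5-methoxyphenol F4. Et3SiH with CF3CO2H in CH2Cl2 at 0 °C reduces F4 to 19.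

**Step 11 (chemoselective bromination).** NBS could touch the other alkoxy rings or benzylic positions of this polyaryl substrate. The fallback sets out from 19 and comes back at 23; the central ring becomes the electrophile instead of the nucleophile. Compound 19 is O-benzylated (BnBr, K2CO3, DMF) to 1-(benzyloxy)-2,6-bis[4-(benzyloxy)benzyl]-3-{2-[3-(benzyloxy)phenyl]ethyl}-5-methoxybenzene F5. Vilsmeier–Haack formylation (POCl3, DMF, 70 °C; aq. NaOAc) reacts only at the free position of the resorcinol-type ring and gives 4-(benzyloxy)-3,5-bis[4-(benzyloxy)benzyl]-2-{2-[3-(benzyloxy)phenyl]ethyl}-6-methoxybenzaldehyde F6. Addition of [4-(benzyloxy)phenyl]magnesium bromide in THF at 0 °C to F6 gives carbinol 23.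

## Further compounds

F1 | step 8 | ({6-[4-(benzyloxy)benzyl]-3-{2-[3-(benzyloxy)phenyl]ethyl}-5-methoxycyclohexa-1,5-dien-1-yl}oxy)trimethylsilane (racemic) | COC1=C(Cc2ccc(OCc3ccccc3)cc2)C(O[Si](C)(C)C)=CC(CCc2cccc(OCc3ccccc3)c2)C1
F2 | step 10 | 2-[4-(benzyloxy)benzyl]-5-{2-[3-(benzyloxy)phenyl]ethyl}-3-methoxy-6-(phenylselanyl)cyclohex-2-en-1-one (racemic, 5,6-trans) | COC1=C(Cc2ccc(OCc3ccccc3)cc2)C(=O)C([Se]c2ccccc2)C(CCc2cccc(OCc3ccccc3)c2)C1
F3 | step 10 | 2-[4-(benzyloxy)benzyl]-5-{2-[3-(benzyloxy)phenyl]ethyl}-3-methoxyphenol | COc1cc(CCc2cccc(OCc3ccccc3)c2)cc(O)c1Cc1ccc(OCc2ccccc2)cc1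
F4 | step 10 | 2-{[4-(benzyloxy)phenyl](hydroxy)methyl}-6-[4-(benzyloxy)benzyl]-3-{2-[3-(benzyloxy)phenyl]ethyl}-5-methoxyphenol (racemic) | COc1cc(CCc2cccc(OCc3ccccc3)c2)c(C(O)c2ccc(OCc3ccccc3)cc2)c(O)c1Cc1ccc(OCc2ccccc2)cc1
F5 | step 11 | 1-(benzyloxy)-2,6-bis[4-(benzyloxy)benzyl]-3-{2-[3-(benzyloxy)phenyl]ethyl}-5-methoxybenzene | COc1cc(CCc2cccc(OCc3ccccc3)c2)c(Cc2ccc(OCc3ccccc3)cc2)c(OCc2ccccc2)c1Cc1ccc(OCc2ccccc2)cc1
F6 | step 11 | 4-(benzyloxy)-3,5-bis[4-(benzyloxy)benzyl]-2-{2-[3-(benzyloxy)phenyl]ethyl}-6-methoxybenzaldehyde | COc1c(C=O)c(CCc2cccc(OCc3ccccc3)c2)c(Cc2ccc(OCc3ccccc3)cc2)c(OCc2ccccc2)c1Cc1ccc(OCc2ccccc2)cc1
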